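Begin in a one-step world, then add the steps of the flask one at a time. These are the flasks and the questions.

| flask | substrate | partner | capture agent | free catalyst | temperature | time |
|---|---|---|---|---|---|---|
| Saturday's | 42 mM | 1.50 equiv | 2.10 mM | 5 mol% | 10 °C | 6.0 h |
| Sunday's | 42 mM | 1.50 equiv | 2.10 mM | 5 mol% | 70 °C | 6.0 h |
| Monday's | 42 mM | 1.50 equiv | 2.10 mM | 5 mol% | 50 °C | 6.0 h |
| Friday's | 42 mM | 1.50 equiv | 2.10 mM | 5 mol% | 30 °C | 6.0 h |

* the best flask by amount of target, in percent of the substrate charged; "all alike" if 1.5 percentage points covers them all (Saturday's / Sunday's / Monday's / Friday's / all alike)
* amount of target at the end, in percent of the substrate charged, Saturday's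
* amount of target at the end, in percent of the substrate charged, Sunday's
* amount of target at the end, in percent of the substrate charged, Monday's
* amount of target at the end, in percent of the substrate charged, Friday's

- percent here means substrate units held: one self-condensation product counts as two
- a step written with two of one species runs at k times the square of its concentration and takes two of it each time
- the list of constants is for 50 °C, to be carried to other temperatures by the activation energies and enthalpies

    substrate + free catalyst ⇌ free catalyst + open intermediate (K1 = 0.71, k1 = 0.17 L mol⁻¹ s⁻¹, Ea1 = 53.0 kJ mol⁻¹, ΔH1 = −37.0 kJ mol⁻¹)
    free catalyst + open intermediate ⇌ catalyst intermediate (K2 = 23 L mol⁻¹, k2 = 0.13 L mol⁻¹ s⁻¹, Ea2 = 47.0 kJ mol⁻¹, ΔH2 = 2.00 kJ mol⁻¹)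
    partner + catalyst intermediate ⇌ free catalyst + target (K3 = 1.0, k3 = 0.036 L mol⁻¹ s⁻¹, Ea3 = 64.0 kJ mol⁻¹, ΔH3 = −35.0 kJ mol⁻¹)
    2 substrate → self-condensation product (k4 = 0.0013 L mol⁻¹ s⁻¹, Ea4 = 68.0 kJ mol⁻¹)
    open intermediate + capture agent → trapped intermediate (k5 = 0.0026 L mol⁻¹ s⁻¹, Ea5 = 57.0 kJ mol⁻¹)
    (constants at 50 °C)

Take Monday's flask, whose temperature is the one the constants belong to, and keep just the swap of substrate into open intermediate on the free catalyst. That swap relaxes with a time constant of 0.323 h, shorter than the 6.0 h run, so it comes to balance with open intermediate at 41.5% of the substrate charged.

Now add the road to target. Open intermediate binds free catalyst to give catalyst intermediate, and partner turns that into target and free catalyst, reversibly. Catalyst intermediate falls back with a time constant of 2.95 min and goes on with partner with one of 7.35 min. The first is shorter, but the two are of like size, so this is no clean pre-equilibrium: 28.6% of what forms goes on to target. Target then behaves as a first-order lag chasing a ceiling. Call the ceiling Q times the open intermediate, where Q is the product of the binding and partner equilibrium constants and the partner concentration, 1.45 at the charge. With the full catalyst charge, the lag time τ is 5.15 h: the return time, the partner step's equilibrium constant over its rate constant times the free catalyst concentration, stretched by one plus the ratio of the two times above. Both of those times are far shorter than τ, so treat catalyst intermediate as steady. At balance, substrate, open intermediate and target stand as one to the constant of the swap to that constant times Q, which gives target 37.6%. The lag delivers 68.8% of that in 6.0 h, so the number becomes 25.9%.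

Add the rest. Capture agent can hold 5.00% of the substrate charged at most, so set it aside. Self-condensation matters, since its first half-life by itself is 2.54 h, shorter than the run. It runs on the square of the substrate, so the pool of substrate, open intermediate and target shrinks by the factor one over one plus x s², where x is 2.36 and s is the substrate's share of the pool. That share is a curve, from 58.5% before target builds to 36.5% at full balance. Replace it by its mean, 47.5%, and my figure for Monday's is 16.9%. Check the error by putting in the ends of the curve instead: they give 14.3% and 19.7%. My reckoning stops at this flask. From the coldest flask to the hottest, self-condensation speeds up by 160 and the partner step by 120, so heat favours the loss somewhat.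

The forecast names Monday's as best, with 0.9% for Saturday's, 2.8% for Sunday's, 19% for Monday's and 10% for Friday's. Its ground is that “50 °C is the compromise”. Its Monday's figure lies above mine.

The simulation gives Monday's as best, with 0.859% for Saturday's, 2.92% for Sunday's, 18.2% for Monday's and 9.33% for Friday's. The forecast held.

Monday's flask ends at 18.2% of target, with open intermediate at 17.3% and partner at 87.8% of its charge, which puts the ceiling at 22.0%. Free catalyst reads 86.2% of its charge there, so τ counted on the free catalyst is 5.97 h, longer than the charge gave, and target stands below its ceiling.

Try the neighbour: Monday's flask with 20 mol% of free catalyst. There τ falls to 1.29 h, the lag delivers 99.1%, and scaling Monday's result by the two lag fractions gives 26.2%. The computed flask gives 23.4%.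

The constants used here come from no measurement.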